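**Plan**
- **Cuts** (coumarin numbering for rings A and B, primes for dihydropyranone ring C, double primes for the side chain): first the O2''–Si bond. Then ring B at C3=C4 and O1–C2, which separates a salicylaldehyde (ring A plus C4) from a ring C acetate (C2, C3). Then ring A at C5–C6 and C8–C8a, and ring C at O1'–C6'.
- **Enabling feature:** ring A (C4a, C5, C6, C7, C8, C8a) is a hexasubstituted 2,4-dimethylresorcinol. C6–C7(O)–C8 with its two methyl groups is the symmetric skeleton of pentan-3-one. C5, C4a, C8a(O) and the exocyclic C4 are the alkylidene malonate of the side-chain aldehyde.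
- **Forward order:** side-chain aldehyde, alkylidene malonate, ring A as a cyclohexane-1,3-dione (Michael–Claisen annulation), dehydrogenation to the resorcylate, ester to aldehyde. Ring C is made separately by cyclodehydration of a hydroxy diketo ester. Ring B closes last by Knoevenagel condensation and lactonisation, and desilylation ends the route.
- **Stereochemistry:** C2'' (S) is bought with ethyl (S)-3-hydroxybutanoate, C1'' (R) comes from its Fráter–Seebach anti-methylation, and C2' (R) is bought with methyl (R)-3-hydroxybutanoate. The ring centres made in the annulation vanish on aromatisation.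

Key step: step 5

Remark on the chemistry: the Michael adduct, the cyclohexanedione and its bromide are mixtures of diastereomers at the new centres and of keto–enol tautomers. They are drawn as keto forms with these centres undefined, because aromatisation removes them.

Step 1
Reactants: 1 ethyl (S)-3-hydroxybutanoate
Product: 2 ethyl (2S,3S)-3-hydroxy-2-methylbutanoate
Conditions: LiN(iPr)2 (2.2 equiv), THF, −78 → −20 °C; MeI, DMPU, −78 → 0 °C
Reagents that add atoms: iodomethane, CI
Why: Fráter–Seebach alkylation, in which the dilithiated alkoxide enolate sits in a six-membered chelate and MeI enters from the face away from the C3 methyl group, so that C2 is set as S (anti to the oxygen) under control of the purchased C3 centre.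

Step 2
Reactants: 2 ethyl (2S,3S)-3-hydroxy-2-methylbutanoate
Product: 3 ethyl (2S,3S)-3-[(tert-butyldiphenylsilyl)oxy]-2-methylbutanoate
Conditions: TBDPSCl, imidazole, DMF, rt
Reagents that add atoms: tert-butyl(chloro)diphenylsilane, CC(C)(C)[Si](Cl)(c1ccccc1)c1ccccc1
Why: Imidazole-promoted silylation of a secondary alcohol is routine, and the tert-butyldiphenylsilyl group is preferred to smaller silyl groups because it has to outlast methoxide in step 5, HBr in step 6 and aqueous HCl in step 10.

Step 3
Reactants: 3 ethyl (2S,3S)-3-[(tert-butyldiphenylsilyl)oxy]-2-methylbutanoate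
Product: 4 (2S,3S)-3-[(tert-butyldiphenylsilyl)oxy]-2-methylbutanal
Conditions: i-Bu2AlH (1.1 equiv), CH2Cl2, −78 °C; MeOH, aq. potassium sodium tartrate
Reagents that add atoms: none
Why: Partial ester reduction with i-Bu2AlH relies on the aluminium hemiacetal being stable at −78 °C until the quench, is well known for β-silyloxy esters, and leaves C2 intact if the aldehyde is used at once without chromatography.

Step 4
Reactants: 4 (2S,3S)-3-[(tert-butyldiphenylsilyl)oxy]-2-methylbutanal, 5 dimethyl malonate
Product: 6 dimethyl 2-{(2R,3S)-3-[(tert-butyldiphenylsilyl)oxy]-2-methylbutylidene}malonate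
Conditions: TiCl4 (2 equiv), pyridine (4 equiv), THF, 0 °C → rt
Reagents that add atoms: none
Why: Knoevenagel condensation in the Lehnert variant, where TiCl4 activates both partners and takes up the water while pyridine is too weak a base to enolise the aldehyde or to deconjugate the product, so the allylic centre keeps its configuration.

Step 5
Reactants: 6 dimethyl 2-{(2R,3S)-3-[(tert-butyldiphenylsilyl)oxy]-2-methylbutylidene}malonate, 7 pentan-3-one
Product: 9 methyl 6-{(2R,3S)-3-[(tert-butyldiphenylsilyl)oxy]butan-2-yl}-3,5-dimethyl-2,4-dioxocyclohexane-1-carboxylate, via Michael adduct 8 (not isolated)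
Conditions: 7 (1.2 equiv), LiN(iPr)2 (1.1 equiv), THF, −78 °C; add 6, −78 °C; then NaOMe (3 equiv), MeOH, −78 → 50 °C; cold 1 M HCl to pH 3
Reagents that add atoms: none
Why: The kinetic lithium enolate of 7 adds at −78 °C to the doubly activated β-carbon of 6 (Michael addition, C5–C6 bond) and the charge comes to rest on the malonate of 8. Methoxide in methanol, matched to the methyl esters, then moves protons so that a small share of the ketone enolate at the remaining CH2 group coexists with a neutral malonate; this carbon attacks one ester in a 6-(enolendo)-exo-trig Claisen closure (C8–C8a bond), methoxide leaves, and deprotonation of the acidic 2-methyl-1,3-dione pulls all earlier equilibria forward. The closest known reaction type is the Michael–Claisen (3+3) annulation of ketone enolates with enoates or alkylidene malonates, and the ring closure itself is the one that operates in dimedone-type condensations of malonates with enones. Four ring stereocentres (C4a, C5, C6, C8) arise without control and need none, since step 6 erases all of them, while C1'' and C2'' are not α to any carbonyl group in 8 or 9 and stay as set. The step needs 1,4-addition instead of γ-deprotonation of 6, which is secured by the low temperature, the high electrophilicity of the malonate acceptor and allylic 1,3-strain that holds the γ-C–H bond in the alkene plane, out of overlap with the π system. Regiochemistry is not in question because 7 is symmetric and either ester gives the same ring, and O-acylation to an enol lactone is reversed by methoxide whereas C-acylation is not.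

Step 6
Reactants: 9 methyl 6-{(2R,3S)-3-[(tert-butyldiphenylsilyl)oxy]butan-2-yl}-3,5-dimethyl-2,4-dioxocyclohexane-1-carboxylate
Product: 11 methyl 6-{(2R,3S)-3-[(tert-butyldiphenylsilyl)oxy]butan-2-yl}-2,4-dihydroxy-3,5-dimethylbenzoate, via bromodione 10 (not isolated)
Conditions: CuBr2 (2.1 equiv), LiBr, MeCN, rt → 70 °C
Reagents that add atoms: none
Why: Halogenation–dehydrohalogenation, the usual aromatisation of 2,4-dioxocyclohexanecarboxylates: CuBr2 brominates the dione enol at C8, enolisation of the C7 ketone towards C6 lets HBr leave in a 1,4-sense with the C5 hydrogen, and the dienone tautomerises to the resorcylate, which has no free ring position left for further bromination.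

Step 7
Reactants: 11 methyl 6-{(2R,3S)-3-[(tert-butyldiphenylsilyl)oxy]butan-2-yl}-2,4-dihydroxy-3,5-dimethylbenzoate
Product: 12 methyl 6-{(2R,3S)-3-[(tert-butyldiphenylsilyl)oxy]butan-2-yl}-2,4-bis(methoxymethoxy)-3,5-dimethylbenzoate
Conditions: NaH (3 equiv), MOMCl (3 equiv), DMF, 0 °C → rt
Reagents that add atoms: chloromethyl methyl ether, COCCl
Why: Williamson-type O-alkylation of both phenoxides with MOMCl, with NaH as base because the hydroxyl ortho to the ester is hydrogen-bonded and flanked by a methyl group.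

Step 8
Reactants: 12 methyl 6-{(2R,3S)-3-[(tert-butyldiphenylsilyl)oxy]butan-2-yl}-2,4-bis(methoxymethoxy)-3,5-dimethylbenzoate
Product: 13 (6-{(2R,3S)-3-[(tert-butyldiphenylsilyl)oxy]butan-2-yl}-2,4-bis(methoxymethoxy)-3,5-dimethylphenyl)methanol
Conditions: LiAlH4, THF, 0 °C → rt
Reagents that add atoms: none
Why: Hydride reduction of a benzoate ester, for which LiAlH4 is small enough to reach the di-ortho-substituted carbonyl group and to which MOM acetals and the silyl ether are inert.

Step 9
Reactants: 13 (6-{(2R,3S)-3-[(tert-butyldiphenylsilyl)oxy]butan-2-yl}-2,4-bis(methoxymethoxy)-3,5-dimethylphenyl)methanol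
Product: 14 6-{(2R,3S)-3-[(tert-butyldiphenylsilyl)oxy]butan-2-yl}-2,4-bis(methoxymethoxy)-3,5-dimethylbenzaldehyde
Conditions: MnO2 (excess), CH2Cl2, rt
Reagents that add atoms: none
Why: MnO2 oxidation of an electron-rich benzylic alcohol stops at the aldehyde stage and is neutral, so the acetals and the silyl ether are untouched.

Step 10
Reactants: 14 6-{(2R,3S)-3-[(tert-butyldiphenylsilyl)oxy]butan-2-yl}-2,4-bis(methoxymethoxy)-3,5-dimethylbenzaldehyde
Product: 15 6-{(2R,3S)-3-[(tert-butyldiphenylsilyl)oxy]butan-2-yl}-2,4-dihydroxy-3,5-dimethylbenzaldehyde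
Conditions: 3 M aq. HCl, THF, 40 °C
Reagents that add atoms: none
Why: Acid hydrolysis of aryl MOM acetals is much faster than cleavage of a hindered secondary tert-butyldiphenylsilyl ether, and keeping O2'' masked stops the hydroxy aldehyde from closing to a lactol and dehydrating to a quinone methide.

Step 11
Reactants: 16 methyl (R)-3-hydroxybutanoate
Product: 17 methyl (R)-3-[(tert-butyldimethylsilyl)oxy]butanoate
Conditions: TBSCl, imidazole, DMF, rt
Reagents that add atoms: tert-butyl(chloro)dimethylsilane, CC(C)(C)[Si](C)(C)Cl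
Why: Routine imidazole-promoted silylation that blocks the hydroxyl group against the strong bases of steps 12 and 13 and does not touch the stereocentre.

Step 12
Reactants: 17 methyl (R)-3-[(tert-butyldimethylsilyl)oxy]butanoate
Product: 18 (R)-3-[(tert-butyldimethylsilyl)oxy]-N-methoxy-N-methylbutanamide
Conditions: MeNH(OMe)·HCl (1.5 equiv), i-PrMgCl (3 equiv), THF, −20 → 0 °C
Reagents that add atoms: N,O-dimethylhydroxylamine hydrochloride, CNOC.Cl
Why: Weinreb amide formation by aminolysis of the ester with the chloromagnesium amide generated from the amine salt and i-PrMgCl, a standard reaction of β-silyloxy esters that is fast enough at low temperature to avoid β-elimination.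

Step 13
Reactants: 18 (R)-3-[(tert-butyldimethylsilyl)oxy]-N-methoxy-N-methylbutanamide, 19 methyl acetoacetate
Product: 20 methyl (R)-7-[(tert-butyldimethylsilyl)oxy]-3,5-dioxooctanoate
Conditions: 19 (2.2 equiv), LiN(iPr)2 (4.4 equiv), THF, 0 °C; add 18, −78 → 0 °C; aq. NH4Cl
Reagents that add atoms: none
Why: γ-Acylation of the acetoacetate dianion, whose terminal carbon is the more nucleophilic site, by a Weinreb amide whose chelated tetrahedral intermediate prevents a second addition; the excess dianion absorbs the acidic proton of the product.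

Step 14
Reactants: 20 methyl (R)-7-[(tert-butyldimethylsilyl)oxy]-3,5-dioxooctanoate
Product: 22 methyl 2-[(2R)-2-methyl-4-oxo-3,4-dihydro-2H-pyran-6-yl]acetate, via hydroxy diketo ester 21 (not isolated)
Conditions: TFA, moist CH2Cl2, 0 °C → rt
Reagents that add atoms: none
Why: Acid removes the silyl group, the freed C7 hydroxyl adds to the C3 ketone in a 6-exo-trig hemiketalisation and loss of water gives the conjugated vinylogous ester (the usual cyclodehydration of δ-hydroxy β-diketones), and since the C7–O bond is never broken the R configuration is kept.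

Step 15
Reactants: 15 6-{(2R,3S)-3-[(tert-butyldiphenylsilyl)oxy]butan-2-yl}-2,4-dihydroxy-3,5-dimethylbenzaldehyde, 22 methyl 2-[(2R)-2-methyl-4-oxo-3,4-dihydro-2H-pyran-6-yl]acetate
Product: 24 5-{(2R,3S)-3-[(tert-butyldiphenylsilyl)oxy]butan-2-yl}-7-hydroxy-6,8-dimethyl-3-[(2R)-2-methyl-4-oxo-3,4-dihydro-2H-pyran-6-yl]-2H-chromen-2-one, via alkylidene ester 23 (not isolated)
Conditions: piperidine (cat.), AcOH (cat.), 4 Å MS, toluene, 80 °C
Reagents that add atoms: none
Why: Knoevenagel condensation followed by lactonisation, the standard coumarin synthesis from salicylaldehydes and activated acetates: the CH2 group of 22 is acidified by the ester and by the vinylogous ketone, piperidine raises the reactivity of the hindered aldehyde through its iminium ion, loss of methanol to the ortho hydroxyl makes the sequence irreversible, and the buffered catalytic amine is too mild to open ring C at C2'.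

Step 16
Reactants: 24 5-{(2R,3S)-3-[(tert-butyldiphenylsilyl)oxy]butan-2-yl}-7-hydroxy-6,8-dimethyl-3-[(2R)-2-methyl-4-oxo-3,4-dihydro-2H-pyran-6-yl]-2H-chromen-2-one
Product: 25 7-hydroxy-5-[(2R,3S)-3-hydroxybutan-2-yl]-6,8-dimethyl-3-[(2R)-2-methyl-4-oxo-3,4-dihydro-2H-pyran-6-yl]-2H-chromen-2-one
Conditions: HF·pyridine, THF, 0 °C → rt
Reagents that add atoms: none
Why: Fluoride-driven cleavage of the silyl ether under weakly acidic conditions spares the lactone, the phenol and the enone and avoids the basic conditions under which ring C could open by retro-oxa-Michael reaction and lose its C2' configuration.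

**Compound list**
1 | ethyl (S)-3-hydroxybutanoate | CCOC(=O)C[C@H](C)O | starting material
2 | ethyl (2S,3S)-3-hydroxy-2-methylbutanoate | CCOC(=O)[C@@H](C)[C@H](C)O | intermediate
3 | ethyl (2S,3S)-3-[(tert-butyldiphenylsilyl)oxy]-2-methylbutanoate | CCOC(=O)[C@@H](C)[C@H](C)O[Si](c1ccccc1)(c1ccccc1)C(C)(C)C | intermediate
4 | (2S,3S)-3-[(tert-butyldiphenylsilyl)oxy]-2-methylbutanal | O=C[C@@H](C)[C@H](C)O[Si](c1ccccc1)(c1ccccc1)C(C)(C)C | intermediate
5 | dimethyl malonate | COC(=O)CC(=O)OC | starting material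
6 | dimethyl 2-{(2R,3S)-3-[(tert-butyldiphenylsilyl)oxy]-2-methylbutylidene}malonate | COC(=O)C(C(=O)OC)=C[C@@H](C)[C@H](C)O[Si](c1ccccc1)(c1ccccc1)C(C)(C)C | intermediate
7 | pentan-3-one | CCC(=O)CC | starting material
8 | dimethyl 2-{(2S,3R)-2-[(tert-butyldiphenylsilyl)oxy]-3,5-dimethyl-6-oxooctan-4-yl}malonate (C4 and C5 undefined) | CCC(=O)C(C)C(C(C(=O)OC)C(=O)OC)[C@@H](C)[C@H](C)O[Si](c1ccccc1)(c1ccccc1)C(C)(C)C | intermediate
9 | methyl 6-{(2R,3S)-3-[(tert-butyldiphenylsilyl)oxy]butan-2-yl}-3,5-dimethyl-2,4-dioxocyclohexane-1-carboxylate (ring centres undefined) | COC(=O)C1C(=O)C(C)C(=O)C(C)C1[C@@H](C)[C@H](C)O[Si](c1ccccc1)(c1ccccc1)C(C)(C)C | intermediate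
10 | methyl 3-bromo-6-{(2R,3S)-3-[(tert-butyldiphenylsilyl)oxy]butan-2-yl}-3,5-dimethyl-2,4-dioxocyclohexane-1-carboxylate (ring centres undefined) | COC(=O)C1C(=O)C(C)(Br)C(=O)C(C)C1[C@@H](C)[C@H](C)O[Si](c1ccccc1)(c1ccccc1)C(C)(C)C | intermediate
11 | methyl 6-{(2R,3S)-3-[(tert-butyldiphenylsilyl)oxy]butan-2-yl}-2,4-dihydroxy-3,5-dimethylbenzoate | COC(=O)c1c(O)c(C)c(O)c(C)c1[C@@H](C)[C@H](C)O[Si](c1ccccc1)(c1ccccc1)C(C)(C)C | intermediate
12 | methyl 6-{(2R,3S)-3-[(tert-butyldiphenylsilyl)oxy]butan-2-yl}-2,4-bis(methoxymethoxy)-3,5-dimethylbenzoate | COC(=O)c1c(OCOC)c(C)c(OCOC)c(C)c1[C@@H](C)[C@H](C)O[Si](c1ccccc1)(c1ccccc1)C(C)(C)C | intermediate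
13 | (6-{(2R,3S)-3-[(tert-butyldiphenylsilyl)oxy]butan-2-yl}-2,4-bis(methoxymethoxy)-3,5-dimethylphenyl)methanol | OCc1c(OCOC)c(C)c(OCOC)c(C)c1[C@@H](C)[C@H](C)O[Si](c1ccccc1)(c1ccccc1)C(C)(C)C | intermediate
14 | 6-{(2R,3S)-3-[(tert-butyldiphenylsilyl)oxy]butan-2-yl}-2,4-bis(methoxymethoxy)-3,5-dimethylbenzaldehyde | O=Cc1c(OCOC)c(C)c(OCOC)c(C)c1[C@@H](C)[C@H](C)O[Si](c1ccccc1)(c1ccccc1)C(C)(C)C | intermediate
15 | 6-{(2R,3S)-3-[(tert-butyldiphenylsilyl)oxy]butan-2-yl}-2,4-dihydroxy-3,5-dimethylbenzaldehyde | O=Cc1c(O)c(C)c(O)c(C)c1[C@@H](C)[C@H](C)O[Si](c1ccccc1)(c1ccccc1)C(C)(C)C | intermediate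
16 | methyl (R)-3-hydroxybutanoate | C[C@@H](O)CC(=O)OC | starting material
17 | methyl (R)-3-[(tert-butyldimethylsilyl)oxy]butanoate | C[C@@H](O[Si](C)(C)C(C)(C)C)CC(=O)OC | intermediate
18 | (R)-3-[(tert-butyldimethylsilyl)oxy]-N-methoxy-N-methylbutanamide | C[C@@H](O[Si](C)(C)C(C)(C)C)CC(=O)N(C)OC | intermediate
19 | methyl acetoacetate | CC(=O)CC(=O)OC | starting material
20 | methyl (R)-7-[(tert-butyldimethylsilyl)oxy]-3,5-dioxooctanoate | C[C@@H](O[Si](C)(C)C(C)(C)C)CC(=O)CC(=O)CC(=O)OC | intermediate
21 | methyl (R)-7-hydroxy-3,5-dioxooctanoate | C[C@@H](O)CC(=O)CC(=O)CC(=O)OC | intermediate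
22 | methyl 2-[(2R)-2-methyl-4-oxo-3,4-dihydro-2H-pyran-6-yl]acetate | COC(=O)CC1=CC(=O)C[C@@H](C)O1 | intermediate
23 | methyl 3-(6-{(2R,3S)-3-[(tert-butyldiphenylsilyl)oxy]butan-2-yl}-2,4-dihydroxy-3,5-dimethylphenyl)-2-[(2R)-2-methyl-4-oxo-3,4-dihydro-2H-pyran-6-yl]prop-2-enoate (alkene geometry undefined) | COC(=O)C(=Cc1c(O)c(C)c(O)c(C)c1[C@@H](C)[C@H](C)O[Si](c1ccccc1)(c1ccccc1)C(C)(C)C)C1=CC(=O)C[C@@H](C)O1 | intermediate
24 | 5-{(2R,3S)-3-[(tert-butyldiphenylsilyl)oxy]butan-2-yl}-7-hydroxy-6,8-dimethyl-3-[(2R)-2-methyl-4-oxo-3,4-dihydro-2H-pyran-6-yl]-2H-chromen-2-one | Cc1c(O)c(C)c2oc(=O)c(C3=CC(=O)C[C@@H](C)O3)cc2c1[C@@H](C)[C@H](C)O[Si](c1ccccc1)(c1ccccc1)C(C)(C)C | intermediate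
25 | 7-hydroxy-5-[(2R,3S)-3-hydroxybutan-2-yl]-6,8-dimethyl-3-[(2R)-2-methyl-4-oxo-3,4-dihydro-2H-pyran-6-yl]-2H-chromen-2-one (CNP0291478.1) | Cc1c(O)c(C)c2oc(=O)c(C3=CC(=O)C[C@@H](C)O3)cc2c1[C@@H](C)[C@H](C)O | target

Total step count: 16.
Longest linear sequence: 12 steps (steps 1–10, 15 and 16). Steps 11–14 form the side branch to ring C.

**Steps most likely to fail**

**Step 5.**
- What may go wrong: the basic enolate may deprotonate the acceptor at its γ-position, with erosion of C1'' or vinylogous loss of the silyloxy group. The crowded C5–C6 bond may form slowly. The adduct may fragment by retro-Michael reaction during the methoxide stage.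
- Fallback: the polarity is reversed, so the Michael addition makes C5–C4a instead of C5–C6. It sets out from aldehyde 4.
- A Horner–Wadsworth–Emmons olefination with diethyl (3-oxopentan-2-yl)phosphonate under mild Ba(OH)2 conditions in wet THF should give the enone (4E,6R,7S)-7-[(tert-butyldiphenylsilyl)oxy]-4,6-dimethyloct-4-en-3-one F1 without epimerising the aldehyde.
- Heating F1 with an excess of dimethyl malonate 5 and NaOMe in MeOH then runs the dimedone-type Michael–Claisen sequence through the same adduct 8. The fallback comes back to the route at 9.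

**Step 6.**
- What may go wrong: the bromine may stay on C8 without elimination. Surplus oxidant may attack the benzylic methyl groups of the electron-rich product. HBr may strip the silyl ether, after which the free alcohol would lactonise onto the neighbouring ester.
- Fallback: halogen-free and acid-free hydride abstraction from a preformed diene. It sets out from 9.
- TMSOTf and Et3N in CH2Cl2 at 0 °C should give methyl 6-{(2R,3S)-3-[(tert-butyldiphenylsilyl)oxy]butan-2-yl}-3,5-dimethyl-2,4-bis[(trimethylsilyl)oxy]cyclohexa-2,4-diene-1-carboxylate F2.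
- DDQ in toluene at rt dehydrogenates this cyclohexadiene to methyl 6-{(2R,3S)-3-[(tert-butyldiphenylsilyl)oxy]butan-2-yl}-3,5-dimethyl-2,4-bis[(trimethylsilyl)oxy]benzoate F3.
- Aqueous citric acid in THF removes the two aryl trimethylsilyl groups. The fallback comes back to the route at 11.

**Step 15.**
- What may go wrong: condensation may be slow at a di-ortho-substituted, electron-rich aldehyde. On long heating, the amine may open ring C, or C2' may erode by retro-oxa-Michael reaction.
- Fallback: the phenol is acylated first, so the C3–C4 bond forms intramolecularly, and ring C is made last under acid. It sets out from Weinreb amide 18 and aldehyde 15.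
- The lithium dienolate of commercial 2,2,6-trimethyl-4H-1,3-dioxin-4-one (LiN(iPr)2, THF, −78 °C) is acylated at its γ-carbon by 18 to give 6-{(4R)-4-[(tert-butyldimethylsilyl)oxy]-2-oxopentyl}-2,2-dimethyl-4H-1,3-dioxin-4-one F4.
- Heating F4 with 15 in toluene at 110 °C releases the acylketene (7R)-7-[(tert-butyldimethylsilyl)oxy]-3,5-dioxooct-1-en-1-one F5.
- F5 acylates the hydroxyl ortho to the aldehyde to give 3-{(2R,3S)-3-[(tert-butyldiphenylsilyl)oxy]butan-2-yl}-2-formyl-5-hydroxy-4,6-dimethylphenyl (7R)-7-[(tert-butyldimethylsilyl)oxy]-3,5-dioxooctanoate F6.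
- Intramolecular Knoevenagel condensation of F6, with a trace of Et3N if needed, closes ring B to (5R)-5-[(tert-butyldimethylsilyl)oxy]-1-(5-{(2R,3S)-3-[(tert-butyldiphenylsilyl)oxy]butan-2-yl}-7-hydroxy-6,8-dimethyl-2-oxo-2H-chromen-3-yl)hexane-1,3-dione F7. Acylation at O7 is reversible at this temperature, whereas closure of ring B is not.
- HF·pyridine then removes both silyl groups, and the freed hydroxyl closes on the ketone next to C3 with loss of water. The fallback comes back to the route at 25.

Further compounds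
F1 | step 5 | (4E,6R,7S)-7-[(tert-butyldiphenylsilyl)oxy]-4,6-dimethyloct-4-en-3-one | CCC(=O)/C(C)=C/[C@@H](C)[C@H](C)O[Si](c1ccccc1)(c1ccccc1)C(C)(C)C
F2 | step 6 | methyl 6-{(2R,3S)-3-[(tert-butyldiphenylsilyl)oxy]butan-2-yl}-3,5-dimethyl-2,4-bis[(trimethylsilyl)oxy]cyclohexa-2,4-diene-1-carboxylate | COC(=O)C1C(O[Si](C)(C)C)=C(C)C(O[Si](C)(C)C)=C(C)C1[C@@H](C)[C@H](C)O[Si](c1ccccc1)(c1ccccc1)C(C)(C)C
F3 | step 6 | methyl 6-{(2R,3S)-3-[(tert-butyldiphenylsilyl)oxy]butan-2-yl}-3,5-dimethyl-2,4-bis[(trimethylsilyl)oxy]benzoate | COC(=O)c1c(O[Si](C)(C)C)c(C)c(O[Si](C)(C)C)c(C)c1[C@@H](C)[C@H](C)O[Si](c1ccccc1)(c1ccccc1)C(C)(C)C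
F4 | step 15 | 6-{(4R)-4-[(tert-butyldimethylsilyl)oxy]-2-oxopentyl}-2,2-dimethyl-4H-1,3-dioxin-4-one | C[C@@H](O[Si](C)(C)C(C)(C)C)CC(=O)CC1=CC(=O)OC(C)(C)O1
F5 | step 15 | (7R)-7-[(tert-butyldimethylsilyl)oxy]-3,5-dioxooct-1-en-1-one | C[C@@H](O[Si](C)(C)C(C)(C)C)CC(=O)CC(=O)C=C=O
F6 | step 15 | 3-{(2R,3S)-3-[(tert-butyldiphenylsilyl)oxy]butan-2-yl}-2-formyl-5-hydroxy-4,6-dimethylphenyl (7R)-7-[(tert-butyldimethylsilyl)oxy]-3,5-dioxooctanoate | O=Cc1c(OC(=O)CC(=O)CC(=O)C[C@@H](C)O[Si](C)(C)C(C)(C)C)c(C)c(O)c(C)c1[C@@H](C)[C@H](C)O[Si](c1ccccc1)(c1ccccc1)C(C)(C)C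
F7 | step 15 | (5R)-5-[(tert-butyldimethylsilyl)oxy]-1-(5-{(2R,3S)-3-[(tert-butyldiphenylsilyl)oxy]butan-2-yl}-7-hydroxy-6,8-dimethyl-2-oxo-2H-chromen-3-yl)hexane-1,3-dione | Cc1c(O)c(C)c2oc(=O)c(C(=O)CC(=O)C[C@@H](C)O[Si](C)(C)C(C)(C)C)cc2c1[C@@H](C)[C@H](C)O[Si](c1ccccc1)(c1ccccc1)C(C)(C)C
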